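**Strategy.** The pyran ring (ring C) is closed last at O1–C2, and the closure is coupled to the 3-O-aroyl group on the neighbouring C3. The ester carbon of the 4-hydroxybenzoate starts as the ortho ester carbon of a cis-4,5-disubstituted 1,3-dioxolane that bridges the oxygens on C2 and C3 of an anti-1,3-diarylpropane-1,2-diol. Acid ionises it to a 2-aryl-1,3-dioxolan-2-ylium ion, and the ring A phenol opens this ion at benzylic C2 with inversion. One operation thus forms O1–C2, sets the 2,3-cis (2R,3R) relationship and unveils the C3 ester. The anti-diol comes from a Sharpless kinetic-resolution epoxy alcohol and an aryl Grignard reagent; hydrogenolysis of five benzyl ethers finishes.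

Key step: step 8

Remark on the chemistry: compounds 1, 2, 5, 11 and 12 are taken as purchasable. The kinetic resolution in step 2 is meant to be stopped near 45% conversion, so at most half of racemic 3 can be carried into 4.

**Step 1**
Reactants: 1 3,4-bis(benzyloxy)benzaldehyde; 2 vinylmagnesium bromide
Product: 3 rac-1-[3,4-bis(benzyloxy)phenyl]prop-2-en-1-ol
Conditions: THF, −78 → 0 °C; aq. NH4Cl
Reagents that add atoms: none
Why: Grignard 1,2-addition to the aromatic aldehyde should give the secondary allylic alcohol as a racemate, whose carbinol centre is sorted out in step 2.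

**Step 2**
Reactants: 3 rac-1-[3,4-bis(benzyloxy)phenyl]prop-2-en-1-ol
Product: 4 (S)-[3,4-bis(benzyloxy)phenyl][(R)-oxiran-2-yl]methanol
Conditions: Ti(OiPr)4 (10 mol %), L-(+)-DIPT (15 mol %), TBHP (0.45 equiv), 4 Å MS, CH2Cl2, −20 °C
Reagents that add atoms: tert-butyl hydroperoxide, CC(C)(C)OO
Why: Sharpless kinetic resolution by Katsuki–Sharpless epoxidation: with L-(+)-DIPT the (R)-enantiomer of 3 should be epoxidised much faster than the (S)-enantiomer and with erythro (anti) selectivity, so the reagent-controlled face selection sets the oxirane carbon as R next to the carbinol centre (S in 4), while unreacted (S)-3 is removed by chromatography.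

**Step 3**
Reactants: 5 3,5-bis(benzyloxy)phenol
Product: 6 3,5-bis(benzyloxy)-2-bromophenol
Conditions: NBS (1.0 equiv), i-Pr2NH (10 mol %), CH2Cl2, −78 → 0 °C
Reagents that add atoms: N-bromosuccinimide, O=C1CCC(=O)N1Br
Why: Amine-catalysed ortho-selective electrophilic bromination of a phenol should place bromine next to the hydroxyl, the para position being flanked by two benzyloxy groups.

**Step 4**
Reactants: 6 3,5-bis(benzyloxy)-2-bromophenol
Product: 7 1-(allyloxy)-3,5-bis(benzyloxy)-2-bromobenzene
Conditions: allyl bromide, K2CO3, DMF, rt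
Reagents that add atoms: allyl bromide, C=CCBr
Why: Williamson ether synthesis masks the phenol as an allyl ether that tolerates the Grignard chemistry and can later be removed under neutral conditions in the presence of benzyl ethers.

**Step 5**
Reactants: 7 1-(allyloxy)-3,5-bis(benzyloxy)-2-bromobenzene; 4 (S)-[3,4-bis(benzyloxy)phenyl][(R)-oxiran-2-yl]methanol
Product: 9 (1S,2R)-3-[2-(allyloxy)-4,6-bis(benzyloxy)phenyl]-1-[3,4-bis(benzyloxy)phenyl]propane-1,2-diol, via aryl Grignard reagent 8 (not isolated)
Conditions: 7, Mg, LiCl, THF, rt (gives 8); 4, i-PrMgCl (1.0 equiv), THF, −40 °C; then 8 (1.5 equiv), CuI (10 mol %), −40 → 0 °C; aq. NH4Cl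
Reagents that add atoms: none
Why: Copper-catalysed SN2 opening of the terminal epoxide by the aryl Grignard reagent at the unsubstituted CH2 carbon forms the C4–C4a bond and leaves both stereocentres of 4 untouched, giving the anti (1S,2R) diol; the hydroxyl of 4 is masked as its magnesium alkoxide.

**Step 6**
Reactants: 9 (1S,2R)-3-[2-(allyloxy)-4,6-bis(benzyloxy)phenyl]-1-[3,4-bis(benzyloxy)phenyl]propane-1,2-diol
Product: 10 (1S,2R)-1-[3,4-bis(benzyloxy)phenyl]-3-[2,4-bis(benzyloxy)-6-hydroxyphenyl]propane-1,2-diol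
Conditions: Pd(PPh3)4 (5 mol %), morpholine, THF, rt
Reagents that add atoms: none
Why: Tsuji–Trost deallylation: zerovalent palladium ionises the aryl allyl ether to a π-allyl complex that morpholine captures, which should free the ring A phenol under neutral conditions without touching the benzyl ethers or the acid-sensitive benzylic diol.

**Step 7**
Reactants: 11 1-(benzyloxy)-4-bromobenzene; 12 tetramethyl orthocarbonate
Product: 14 1-(benzyloxy)-4-(trimethoxymethyl)benzene (trimethyl 4-(benzyloxy)orthobenzoate), via aryl Grignard reagent 13 (not isolated)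
Conditions: 11, Mg, THF, reflux (gives 13); 12, THF, reflux; aq. NaHCO3
Reagents that add atoms: none
Why: Tschitschibabin ortho ester synthesis: the aryl Grignard reagent displaces one methoxide from the orthocarbonate, and the resulting ortho ester should not react further under these conditions.

**Step 8**
Reactants: 10 (1S,2R)-1-[3,4-bis(benzyloxy)phenyl]-3-[2,4-bis(benzyloxy)-6-hydroxyphenyl]propane-1,2-diol; 14 1-(benzyloxy)-4-(trimethoxymethyl)benzene
Product: 17 (2R,3R)-5,7-bis(benzyloxy)-2-[3,4-bis(benzyloxy)phenyl]chroman-3-yl 4-(benzyloxy)benzoate, via cyclic ortho ester 15 (not isolated), via dioxolanylium ion 16 (not isolated)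
Conditions: 14 (1.5 equiv), PPTS (10 mol %), 4 Å MS, CH2Cl2, rt; then BF3·OEt2 (20 mol %), −40 °C → rt; Et3N quench
Reagents that add atoms: none
Why: Acid-catalysed ortho ester exchange on the anti-diol of 10 should give the cis-4,5-disubstituted 2-aryl-2-methoxy-1,3-dioxolane 15, and loss of methoxide gives the 2-aryl-1,3-dioxolan-2-ylium ion 16, in which the oxygen on benzylic C2 has become a leaving group whose departure turns the ortho ester carbon into the ester carbonyl. The closest known reaction type is the ortho ester-mediated cyclisation of 1-aryl-3-(2-hydroxyaryl)propane-1,2-diols to flavan-3-yl esters, an intramolecular case of acyloxonium opening as in Woodward–Prévost and Kolb–Sharpless chemistry. The temporary dioxolane closes by acetal exchange at the ortho ester carbon (5-exo attack on the dialkoxycarbenium carbon), and the pyran ring closes 6-exo-tet by attack of the phenol oxygen on C2 anti to the departing dioxolane oxygen. C2 is therefore set by inversion of the S benzylic carbinol centre of 10 (giving 2R), while C3 keeps the configuration fixed in step 2 and ends up carrying the 4-(benzyloxy)benzoate, so the 2,3-cis array follows from the anti-diol. The step needs attack at C2 and not at C3 (5-exo-tet to a dihydrobenzofuran) and an SN2-like opening without prior ionisation to a free benzylic cation; benzylic activation directs the phenol to C2, and the low temperature, the weakly polar solvent and the high stability of the aryl-substituted dioxolanylium ion are meant to keep the C2–O bond intact until the phenol displaces it.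

**Step 9**
Reactants: 17 (2R,3R)-5,7-bis(benzyloxy)-2-[3,4-bis(benzyloxy)phenyl]chroman-3-yl 4-(benzyloxy)benzoate
Product: 18 (2R,3R)-2-(3,4-dihydroxyphenyl)-5,7-dihydroxychroman-3-yl 4-hydroxybenzoate (epicatechin 3-O-p-hydroxybenzoate)
Conditions: H2 (1 atm), Pd(OH)2/C, THF–MeOH, rt
Reagents that add atoms: none
Why: Catalytic hydrogenolysis should cleave all five benzyl ethers under neutral conditions that leave the secondary benzoate ester and both stereocentres untouched.

**Compound list**
1 | 3,4-bis(benzyloxy)benzaldehyde | O=Cc1ccc(OCc2ccccc2)c(OCc2ccccc2)c1 | starting material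
2 | vinylmagnesium bromide | C=C[Mg]Br | starting material
3 | rac-1-[3,4-bis(benzyloxy)phenyl]prop-2-en-1-ol | C=CC(O)c1ccc(OCc2ccccc2)c(OCc2ccccc2)c1 | intermediate
4 | (S)-[3,4-bis(benzyloxy)phenyl][(R)-oxiran-2-yl]methanol | O[C@H]([C@H]1CO1)c1ccc(OCc2ccccc2)c(OCc2ccccc2)c1 | intermediate
5 | 3,5-bis(benzyloxy)phenol | Oc1cc(OCc2ccccc2)cc(OCc2ccccc2)c1 | starting material
6 | 3,5-bis(benzyloxy)-2-bromophenol | Oc1cc(OCc2ccccc2)cc(OCc2ccccc2)c1Br | intermediate
7 | 1-(allyloxy)-3,5-bis(benzyloxy)-2-bromobenzene | C=CCOc1cc(OCc2ccccc2)cc(OCc2ccccc2)c1Br | intermediate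
8 | [2-(allyloxy)-4,6-bis(benzyloxy)phenyl]magnesium bromide | C=CCOc1cc(OCc2ccccc2)cc(OCc2ccccc2)c1[Mg]Br | intermediate
9 | (1S,2R)-3-[2-(allyloxy)-4,6-bis(benzyloxy)phenyl]-1-[3,4-bis(benzyloxy)phenyl]propane-1,2-diol | O[C@H](Cc1c(OCC=C)cc(OCc2ccccc2)cc1OCc1ccccc1)[C@@H](O)c1ccc(OCc2ccccc2)c(OCc2ccccc2)c1 | intermediate
10 | (1S,2R)-1-[3,4-bis(benzyloxy)phenyl]-3-[2,4-bis(benzyloxy)-6-hydroxyphenyl]propane-1,2-diol | O[C@H](Cc1c(O)cc(OCc2ccccc2)cc1OCc1ccccc1)[C@@H](O)c1ccc(OCc2ccccc2)c(OCc2ccccc2)c1 | intermediate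
11 | 1-(benzyloxy)-4-bromobenzene | Brc1ccc(OCc2ccccc2)cc1 | starting material
12 | tetramethyl orthocarbonate | COC(OC)(OC)OC | starting material
13 | [4-(benzyloxy)phenyl]magnesium bromide | Br[Mg]c1ccc(OCc2ccccc2)cc1 | intermediate
14 | 1-(benzyloxy)-4-(trimethoxymethyl)benzene | COC(OC)(OC)c1ccc(OCc2ccccc2)cc1 | intermediate
15 | (4S,5R)-cis cyclic ortho ester: 3,5-bis(benzyloxy)-2-({2-[4-(benzyloxy)phenyl]-4-[3,4-bis(benzyloxy)phenyl]-2-methoxy-1,3-dioxolan-5-yl}methyl)phenol, both epimers at the ortho ester carbon | Oc1cc(OCc2ccccc2)cc(OCc2ccccc2)c1C[C@H]1OC(OC)(c2ccc(OCc3ccccc3)cc2)O[C@H]1c1ccc(OCc2ccccc2)c(OCc2ccccc2)c1 | intermediate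
16 | (4S,5R)-cis 2-[4-(benzyloxy)phenyl]-4-[3,4-bis(benzyloxy)phenyl]-5-[2,4-bis(benzyloxy)-6-hydroxybenzyl]-1,3-dioxolan-2-ylium ion | Oc1cc(OCc2ccccc2)cc(OCc2ccccc2)c1C[C@H]1OC(c2ccc(OCc3ccccc3)cc2)=[O+][C@H]1c1ccc(OCc2ccccc2)c(OCc2ccccc2)c1 | intermediate
17 | (2R,3R)-5,7-bis(benzyloxy)-2-[3,4-bis(benzyloxy)phenyl]chroman-3-yl 4-(benzyloxy)benzoate | O=C(O[C@@H]1Cc2c(OCc3ccccc3)cc(OCc3ccccc3)cc2O[C@@H]1c1ccc(OCc2ccccc2)c(OCc2ccccc2)c1)c1ccc(OCc2ccccc2)cc1 | intermediate
18 | (2R,3R)-2-(3,4-dihydroxyphenyl)-5,7-dihydroxychroman-3-yl 4-hydroxybenzoate | O=C(O[C@@H]1Cc2c(O)cc(O)cc2O[C@@H]1c1ccc(O)c(O)c1)c1ccc(O)cc1 | target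

**Step count.** Total: 9 steps. Longest linear sequence: 6 steps (steps 1, 2, 5, 6, 8, 9; the branch through steps 3 and 4 is equally long).

**Steps most likely to fail**

Step 8. Ion 16 may ionise further at its benzylic C–O bond to an open benzylic cation before the phenol attacks; reclosure of that cation would erode the 2,3-cis selectivity, and attack of the phenol at C3 would give a five-membered ring instead. The fallback separates ring closure from ester formation and sets out from 10. Mitsunobu cyclisation (PPh3, DIAD, THF, 0 °C), in which the phenoxide displaces the benzylic oxyphosphonium group with inversion, should give (2R,3R)-5,7-bis(benzyloxy)-2-[3,4-bis(benzyloxy)phenyl]chroman-3-ol F1. Steglich esterification of F1 with 4-(benzyloxy)benzoic acid (DCC, DMAP, CH2Cl2) comes back to the route at 17.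

Step 2. The titanium–tartrate catalyst may discriminate too weakly between the enantiomers of this electron-rich aryl vinyl carbinol, so that the epoxy alcohol forms with insufficient enantiomeric purity. The fallback moves the resolution to an enzyme and sets out from 3. Lipase-catalysed acylation (Candida antarctica lipase B, vinyl acetate, MTBE) should acylate the (R)-enantiomer (Kazlauskas rule) to (R)-1-[3,4-bis(benzyloxy)phenyl]prop-2-en-1-yl acetate F2, which is separated from the unreacted (S)-alcohol. Methanolysis (K2CO3, MeOH) gives (R)-1-[3,4-bis(benzyloxy)phenyl]prop-2-en-1-ol F3. Epoxidation of enantiopure F3 with Ti(OiPr)4, L-(+)-DIPT and TBHP is then a matched, purely diastereoselective reaction and comes back to the route at 4.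

Step 5. Transfer of the di-ortho-substituted aryl group from copper to the epoxide may be sluggish, and the magnesium alkoxide of 4 may undergo Payne rearrangement before ring opening occurs. The fallback replaces organocopper chemistry by a Lewis acid-promoted aryllithium opening of a protected epoxide and sets out from 4. Silylation (Et3SiCl, imidazole, DMF) gives triethyl{(S)-[3,4-bis(benzyloxy)phenyl][(R)-oxiran-2-yl]methoxy}silane F4. Bromide 7 is converted by bromine–lithium exchange (n-BuLi, THF, −78 °C) into [2-(allyloxy)-4,6-bis(benzyloxy)phenyl]lithium F5, which should open F4 at the terminal carbon under BF3·OEt2 activation at −78 °C to give (1S,2R)-3-[2-(allyloxy)-4,6-bis(benzyloxy)phenyl]-1-[3,4-bis(benzyloxy)phenyl]-1-(triethylsilyloxy)propan-2-ol F6. TBAF in THF then frees the benzylic hydroxyl and the route is rejoined at 9.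

**Further compounds**
F1 | step 8 | (2R,3R)-5,7-bis(benzyloxy)-2-[3,4-bis(benzyloxy)phenyl]chroman-3-ol | O[C@@H]1Cc2c(OCc3ccccc3)cc(OCc3ccccc3)cc2O[C@@H]1c1ccc(OCc2ccccc2)c(OCc2ccccc2)c1
F2 | step 2 | (R)-1-[3,4-bis(benzyloxy)phenyl]prop-2-en-1-yl acetate | C=C[C@@H](OC(C)=O)c1ccc(OCc2ccccc2)c(OCc2ccccc2)c1
F3 | step 2 | (R)-1-[3,4-bis(benzyloxy)phenyl]prop-2-en-1-ol | C=C[C@@H](O)c1ccc(OCc2ccccc2)c(OCc2ccccc2)c1
F4 | step 5 | triethyl{(S)-[3,4-bis(benzyloxy)phenyl][(R)-oxiran-2-yl]methoxy}silane | CC[Si](CC)(CC)O[C@H]([C@H]1CO1)c1ccc(OCc2ccccc2)c(OCc2ccccc2)c1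
F5 | step 5 | [2-(allyloxy)-4,6-bis(benzyloxy)phenyl]lithium | [Li]c1c(OCC=C)cc(OCc2ccccc2)cc1OCc1ccccc1
F6 | step 5 | (1S,2R)-3-[2-(allyloxy)-4,6-bis(benzyloxy)phenyl]-1-[3,4-bis(benzyloxy)phenyl]-1-(triethylsilyloxy)propan-2-ol | O[C@H](Cc1c(OCC=C)cc(OCc2ccccc2)cc1OCc1ccccc1)[C@@H](O[Si](CC)(CC)CC)c1ccc(OCc2ccccc2)c(OCc2ccccc2)c1
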